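The cyclohexanone ring (C1 ketone, C2–C3 epoxide, C4 angelate, C5 side chain, C6 acetate) is cut into the halves C2–C3–C4 and C5–C6–C1. In one flask a Liebeskind–Srogl acylation joins the stannylated C2 of a (Z)-3-stannylbutenal to the thioester carbon C1 of a chiral allylboronate, and the (Z)-4-oxo-enal so formed closes C4–C5 at once by allylboration. The step exploits the exocyclic methylene on the C5 substituent beside the C4 carbinol (homoallylic alcohol) and the acyl–alkenyl character of C1–C2. The C6 stereocentre and the alkene geometry of the boronate fix C4 and C5; hydroxyl-directed epoxidation and angeloylation complete the target.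

Key step: step 13

Remark: ring atoms are numbered C1 to C6 as in the paragraph above; the ketoreductase of step 6 is assumed to come from a commercial screening panel, and the enzyme that gives the (2S)-alcohol is used.

Step 1
Reactants: 1 3-(trimethylsilyl)prop-2-ynal
Product: 2 (3R)-1-(trimethylsilyl)hex-5-en-1-yn-3-ol
Conditions: (+)-Ipc2B(allyl) (preformed, salt-free), Et2O, −78 °C; then NaOH, H2O2, 0 °C
Reagents that add atoms: (+)-B-allyldiisopinocampheylborane, C=CCB(C1CC2CC(C1C)C2(C)C)C1CC2CC(C1C)C2(C)C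
Why: Brown asymmetric allylboration through a chair Zimmerman–Traxler transition state, in which the isopinocampheyl groups of the (+)-reagent should steer the allyl group to the aldehyde face that gives the (3R)-carbinol.

Step 2
Reactants: 2 (3R)-1-(trimethylsilyl)hex-5-en-1-yn-3-ol
Product: 3 (3R)-6-methyl-1-(trimethylsilyl)hept-5-en-1-yn-3-ol
Conditions: second-generation Grubbs catalyst (3 mol%), 2-methylbut-2-ene (excess), CH2Cl2, 40 °C
Reagents that add atoms: 2-methylbut-2-ene, CC=C(C)C
Why: Olefin cross-metathesis with excess 2-methylbut-2-ene should turn the terminal vinyl group into the prenyl-type alkene, while the silyl-capped alkyne stays out of enyne metathesis.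

Step 3
Reactants: 3 (3R)-6-methyl-1-(trimethylsilyl)hept-5-en-1-yn-3-ol
Product: 4 triethyl{[(3R)-6-methyl-1-(trimethylsilyl)hept-5-en-1-yn-3-yl]oxy}silane
Conditions: Et3SiCl, imidazole, CH2Cl2, 0 °C
Reagents that add atoms: chlorotriethylsilane, CC[Si](Cl)(CC)CC
Why: Standard silylation of the secondary propargylic alcohol keeps this oxygen out of the later acylation and acetylation.

Step 4
Reactants: 4 triethyl{[(3R)-6-methyl-1-(trimethylsilyl)hept-5-en-1-yn-3-yl]oxy}silane
Product: 5 triethyl{[(2R)-1-[(2S)-3,3-dimethyloxiran-2-yl]-4-(trimethylsilyl)but-3-yn-2-yl]oxy}silane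
Conditions: L-fructose-derived Shi ketone (30 mol%), Oxone (2KHSO5·KHSO4·K2SO4), K2CO3, Bu4NHSO4, MeCN–CH2(OMe)2–aqueous Na2B4O7 buffer, 0 °C
Reagents that add atoms: potassium peroxymonosulfate, [K+].[O-]S(=O)(=O)OO
Why: Shi asymmetric epoxidation, in which the dioxirane of the L-fructose-derived ketone (mirror image of the usual D-fructose catalyst) should attack the electron-rich trisubstituted alkene through a spiro transition state under catalyst control and set the (2S) oxirane carbon, the alkyne being inert.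

Step 5
Reactants: 5 triethyl{[(2R)-1-[(2S)-3,3-dimethyloxiran-2-yl]-4-(trimethylsilyl)but-3-yn-2-yl]oxy}silane
Product: 7 S-ethyl (5R)-6-[(2S)-3,3-dimethyloxiran-2-yl]-2-oxo-5-[(triethylsilyl)oxy]hex-3-ynethioate, via lithium acetylide 6 (not isolated)
Conditions: MeLi·LiBr, THF, 0 to 23 °C; then added to EtSC(O)C(O)SEt (3 equiv), THF, −78 °C; NH4Cl aq.
Reagents that add atoms: S,S-diethyl dithiooxalate, CCSC(=O)C(=O)SCC
Why: Methyllithium cleaves the alkynyl C–Si bond to the lithium acetylide, which should be acylated once by the excess dithiooxalate at −78 °C (inverse addition), the tetrahedral adduct shielding the product from a second addition.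

Step 6
Reactants: 7 S-ethyl (5R)-6-[(2S)-3,3-dimethyloxiran-2-yl]-2-oxo-5-[(triethylsilyl)oxy]hex-3-ynethioate
Product: 8 S-ethyl (2S,5R)-6-[(2S)-3,3-dimethyloxiran-2-yl]-2-hydroxy-5-[(triethylsilyl)oxy]hex-3-ynethioate
Conditions: ketoreductase, NADP+ (cat.), iPrOH, phosphate buffer pH 6.5–MTBE, 25 °C
Reagents that add atoms: none
Why: Enzymatic ketone reduction by a ketoreductase (NADPH-dependent oxidoreductase), in which hydride should reach one face of the activated 2-oxo group inside the enzyme pocket to set the (2S)-carbinol, with isopropanol recycling the cofactor.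

Step 7
Reactants: 8 S-ethyl (2S,5R)-6-[(2S)-3,3-dimethyloxiran-2-yl]-2-hydroxy-5-[(triethylsilyl)oxy]hex-3-ynethioate
Product: 9 S-ethyl (2S,5R)-2-acetoxy-6-[(2S)-3,3-dimethyloxiran-2-yl]-5-[(triethylsilyl)oxy]hex-3-ynethioate
Conditions: Ac2O, pyridine, DMAP (5 mol%), CH2Cl2, 0 °C
Reagents that add atoms: acetic anhydride, CC(=O)OC(C)=O
Why: Acetylation of the secondary alcohol under mild acyl-transfer catalysis at 0 °C should leave the acidic C2–H stereocentre untouched.

Step 8
Reactants: 9 S-ethyl (2S,5R)-2-acetoxy-6-[(2S)-3,3-dimethyloxiran-2-yl]-5-[(triethylsilyl)oxy]hex-3-ynethioate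
Product: 10 S-ethyl (2S,5R)-2-acetoxy-6-[(2S)-3,3-dimethyloxiran-2-yl]-5-hydroxyhex-3-ynethioate
Conditions: Bu4NF, AcOH (1:1.2), THF, 0 °C
Reagents that add atoms: none
Why: Buffered fluoride desilylation should remove the triethylsilyl ether, the near-neutral medium sparing thioester, acetate and the epoxide next to the freed hydroxyl.

Step 9
Reactants: 10 S-ethyl (2S,5R)-2-acetoxy-6-[(2S)-3,3-dimethyloxiran-2-yl]-5-hydroxyhex-3-ynethioate
Product: 11 S-ethyl (2S,3Z,5R)-2-acetoxy-6-[(2S)-3,3-dimethyloxiran-2-yl]-5-hydroxy-4-(tributylstannyl)hex-3-enethioate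
Conditions: [Cp*RuCl]4 (2.5 mol%), Bu3SnH, CH2Cl2, 23 °C
Reagents that add atoms: tributyltin hydride, CCCC[SnH](CCCC)CCCC
Why: Hydroxyl-directed ruthenium-catalysed trans-hydrostannation, in which hydrogen bonding of the free propargylic OH to the Ru–Cl unit should place tin on the proximal alkyne carbon and the anti addition of H and Sn should put the acetoxy-bearing carbon cis to tin.

Step 10
Reactants: 11 S-ethyl (2S,3Z,5R)-2-acetoxy-6-[(2S)-3,3-dimethyloxiran-2-yl]-5-hydroxy-4-(tributylstannyl)hex-3-enethioate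
Product: 12 S-ethyl (2S,3E,5R)-2-acetoxy-6-[(2S)-3,3-dimethyloxiran-2-yl]-5-hydroxy-4-[(4,4,5,5-tetramethyl-1,3,2-dioxaborolan-2-yl)methyl]hex-3-enethioate
Conditions: copper thiophene-2-carboxylate CuTC (CuO2CC4H3S, 1.5 equiv), ICH2Bpin, DMF, 0 to 23 °C
Reagents that add atoms: 2-(iodomethyl)-4,4,5,5-tetramethyl-1,3,2-dioxaborolane, ICB1OC(C)(C)C(C)(C)O1
Why: Copper-mediated Stille-type alkylation, in which tin-to-copper exchange and capture of the alkenylcopper by the SN2-active iodomethylboronate should proceed with retention of alkene geometry and give the allylboronate whose acetoxy-bearing arm is cis to CH2B.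

Step 11
Reactants: 13 but-2-yn-1-ol
Product: 15 (2Z)-3-(tributylstannyl)but-2-en-1-ol, via sodium alkenylaluminate 14 (not isolated)
Conditions: NaAlH2(OCH2CH2OMe)2, THF, 0 °C; then Bu3SnOTf, −78 to 23 °C; Rochelle salt aq.
Reagents that add atoms: tributyltin triflate, CCCC[Sn](CCCC)(CCCC)OS(=O)(=O)C(F)(F)F
Why: Alkoxide-directed trans-hydroalumination delivers aluminium to C3 within a five-membered chelate, and tin-for-aluminium exchange with retention should give the alkenylstannane with tin cis to CH2OH.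

Step 12
Reactants: 15 (2Z)-3-(tributylstannyl)but-2-en-1-ol
Product: 16 (2Z)-3-(tributylstannyl)but-2-enal
Conditions: MnO2, CH2Cl2, 23 °C
Reagents that add atoms: none
Why: Allylic oxidation with MnO2 should give the enal without Z to E isomerisation or destannylation.

Step 13
Reactants: 12 S-ethyl (2S,3E,5R)-2-acetoxy-6-[(2S)-3,3-dimethyloxiran-2-yl]-5-hydroxy-4-[(4,4,5,5-tetramethyl-1,3,2-dioxaborolan-2-yl)methyl]hex-3-enethioate; 16 (2Z)-3-(tributylstannyl)but-2-enal
Product: 18 (1S,5R,6R)-6-{(3R)-4-[(2S)-3,3-dimethyloxiran-2-yl]-3-hydroxybut-1-en-2-yl}-5-hydroxy-3-methyl-2-oxocyclohex-3-en-1-yl acetate, via (Z)-4-oxo-enal allylboronate 17 (not isolated)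
Conditions: Pd2(dba)3 (5 mol%), P(2-furyl)3 (20 mol%), CuO2PPh2 (1.5 equiv), THF, 23 to 40 °C; NaHCO3 aq.
Reagents that add atoms: none
Why: Zerovalent palladium inserts into the C–S bond of thioester 12, copper diphenylphosphinate takes up the thiolate and relays the alkenyl group of 16 from tin to palladium with retention, and reductive elimination forms C1–C2 (Liebeskind–Srogl ketone synthesis); the (Z)-4-oxo-enal 17 then closes C4–C5 spontaneously, the closest precedent being the ring-closing allylboration of formyl-tethered allylboronates. The carbocycle closes in 6-exo-trig mode through a bicyclic chair Zimmerman–Traxler transition state with boron on the aldehyde oxygen, which also creates the exocyclic methylene. Because the C6 arm is cis to CH2B on the boronate alkene it sits axial in that chair, so the C4 hydroxyl and the C5 side chain should come out cis. The face of C5 is set by the C6 stereocentre: allylic 1,3-strain holds C6–H in the alkene plane and the tether forces C1 onto the attacking face, which leaves the acetate on the other face and therefore trans to the C5 side chain. The step needs coupling to precede bimolecular allylboration and tin, not boron, to pass to copper; the slow room-temperature reaction of a hindered pinacol allylboronate with an enal and the base-free conditions should secure both, and the electron-poor aldehyde of 17 should make the closure fast.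

Step 14
Reactants: 18 (1S,5R,6R)-6-{(3R)-4-[(2S)-3,3-dimethyloxiran-2-yl]-3-hydroxybut-1-en-2-yl}-5-hydroxy-3-methyl-2-oxocyclohex-3-en-1-yl acetate
Product: 19 (1S,3S,4R,5S,6S)-4-{(3R)-4-[(2S)-3,3-dimethyloxiran-2-yl]-3-hydroxybut-1-en-2-yl}-5-hydroxy-1-methyl-2-oxo-7-oxabicyclo[4.1.0]heptan-3-yl acetate
Conditions: tBuOOH (anhydrous, decane), PhCH2NMe3OH (10 mol%), THF, −20 °C
Reagents that add atoms: tert-butyl hydroperoxide, CC(C)(C)OO
Why: Hydroxyl-directed Weitz–Scheffer epoxidation, in which the peroxide anion, hydrogen-bonded to the ring C4 hydroxyl, should add to the enone from the face of that hydroxyl and set C2 and C3 cis to it, the electron-rich side-chain alkene being inert to the nucleophilic oxidant.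

Step 15
Reactants: 19 (1S,3S,4R,5S,6S)-4-{(3R)-4-[(2S)-3,3-dimethyloxiran-2-yl]-3-hydroxybut-1-en-2-yl}-5-hydroxy-1-methyl-2-oxo-7-oxabicyclo[4.1.0]heptan-3-yl acetate
Product: 20 CNP0407453.2
Conditions: angelic acid, 2,4,6-trichlorobenzoyl chloride, Et3N, toluene, 23 °C; then 19, toluene, 75 °C
Reagents that add atoms: angelic acid, C/C=C(/C)C(=O)O
Why: Yamaguchi esterification through the mixed angelic 2,4,6-trichlorobenzoic anhydride should acylate both secondary alcohols, and leaving out DMAP should avoid Z to E isomerisation of the angelate.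

Compound list
1 | 3-(trimethylsilyl)prop-2-ynal | C[Si](C)(C)C#CC=O | starting material
2 | (3R)-1-(trimethylsilyl)hex-5-en-1-yn-3-ol | C=CC[C@@H](O)C#C[Si](C)(C)C | intermediate
3 | (3R)-6-methyl-1-(trimethylsilyl)hept-5-en-1-yn-3-ol | CC(C)=CC[C@@H](O)C#C[Si](C)(C)C | intermediate
4 | triethyl{[(3R)-6-methyl-1-(trimethylsilyl)hept-5-en-1-yn-3-yl]oxy}silane | CC(C)=CC[C@@H](O[Si](CC)(CC)CC)C#C[Si](C)(C)C | intermediate
5 | triethyl{[(2R)-1-[(2S)-3,3-dimethyloxiran-2-yl]-4-(trimethylsilyl)but-3-yn-2-yl]oxy}silane | C[Si](C)(C)C#C[C@H](O[Si](CC)(CC)CC)C[C@@H]1OC1(C)C | intermediate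
6 | lithium (3R)-4-[(2S)-3,3-dimethyloxiran-2-yl]-3-[(triethylsilyl)oxy]but-1-yn-1-ide | [Li]C#C[C@H](O[Si](CC)(CC)CC)C[C@@H]1OC1(C)C | intermediate
7 | S-ethyl (5R)-6-[(2S)-3,3-dimethyloxiran-2-yl]-2-oxo-5-[(triethylsilyl)oxy]hex-3-ynethioate | CCSC(=O)C(=O)C#C[C@H](O[Si](CC)(CC)CC)C[C@@H]1OC1(C)C | intermediate
8 | S-ethyl (2S,5R)-6-[(2S)-3,3-dimethyloxiran-2-yl]-2-hydroxy-5-[(triethylsilyl)oxy]hex-3-ynethioate | CCSC(=O)[C@@H](O)C#C[C@H](O[Si](CC)(CC)CC)C[C@@H]1OC1(C)C | intermediate
9 | S-ethyl (2S,5R)-2-acetoxy-6-[(2S)-3,3-dimethyloxiran-2-yl]-5-[(triethylsilyl)oxy]hex-3-ynethioate | CCSC(=O)[C@@H](OC(C)=O)C#C[C@H](O[Si](CC)(CC)CC)C[C@@H]1OC1(C)C | intermediate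
10 | S-ethyl (2S,5R)-2-acetoxy-6-[(2S)-3,3-dimethyloxiran-2-yl]-5-hydroxyhex-3-ynethioate | CCSC(=O)[C@@H](OC(C)=O)C#C[C@H](O)C[C@@H]1OC1(C)C | intermediate
11 | S-ethyl (2S,3Z,5R)-2-acetoxy-6-[(2S)-3,3-dimethyloxiran-2-yl]-5-hydroxy-4-(tributylstannyl)hex-3-enethioate | CCSC(=O)[C@@H](OC(C)=O)/C=C(\[Sn](CCCC)(CCCC)CCCC)[C@H](O)C[C@@H]1OC1(C)C | intermediate
12 | S-ethyl (2S,3E,5R)-2-acetoxy-6-[(2S)-3,3-dimethyloxiran-2-yl]-5-hydroxy-4-[(4,4,5,5-tetramethyl-1,3,2-dioxaborolan-2-yl)methyl]hex-3-enethioate | CCSC(=O)[C@@H](OC(C)=O)/C=C(\CB1OC(C)(C)C(C)(C)O1)[C@H](O)C[C@@H]1OC1(C)C | intermediate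
13 | but-2-yn-1-ol | CC#CCO | starting material
14 | sodium 2,2-bis(2-methoxyethoxy)-3-methyl-2,5-dihydro-1,2-oxaaluminol-2-uide (cyclic alkenyl alkoxy aluminate) | CC1=CCO[Al-]1(OCCOC)OCCOC.[Na+] | intermediate
15 | (2Z)-3-(tributylstannyl)but-2-en-1-ol | CCCC[Sn](CCCC)(CCCC)/C(C)=C\CO | intermediate
16 | (2Z)-3-(tributylstannyl)but-2-enal | CCCC[Sn](CCCC)(CCCC)/C(C)=C\C=O | intermediate
17 | (2Z,5S,6E,8R)-9-[(2S)-3,3-dimethyloxiran-2-yl]-8-hydroxy-3-methyl-1,4-dioxo-7-[(4,4,5,5-tetramethyl-1,3,2-dioxaborolan-2-yl)methyl]nona-2,6-dien-5-yl acetate | O=C/C=C(C)\C(=O)[C@@H](OC(C)=O)/C=C(\CB1OC(C)(C)C(C)(C)O1)[C@H](O)C[C@@H]1OC1(C)C | intermediate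
18 | (1S,5R,6R)-6-{(3R)-4-[(2S)-3,3-dimethyloxiran-2-yl]-3-hydroxybut-1-en-2-yl}-5-hydroxy-3-methyl-2-oxocyclohex-3-en-1-yl acetate | C=C([C@@H]1[C@H](O)C=C(C)C(=O)[C@H]1OC(C)=O)[C@H](O)C[C@@H]1OC1(C)C | intermediate
19 | (1S,3S,4R,5S,6S)-4-{(3R)-4-[(2S)-3,3-dimethyloxiran-2-yl]-3-hydroxybut-1-en-2-yl}-5-hydroxy-1-methyl-2-oxo-7-oxabicyclo[4.1.0]heptan-3-yl acetate | C=C([C@@H]1[C@H](O)[C@@H]2O[C@]2(C)C(=O)[C@H]1OC(C)=O)[C@H](O)C[C@@H]1OC1(C)C | intermediate
20 | CNP0407453.2, (1S,2S,3R,4S,6S)-4-acetoxy-3-{(3R)-4-[(2S)-3,3-dimethyloxiran-2-yl]-3-[(Z)-2-methylbut-2-enoyloxy]but-1-en-2-yl}-6-methyl-5-oxo-7-oxabicyclo[4.1.0]heptan-2-yl (Z)-2-methylbut-2-enoate | C=C([C@@H]1[C@H](OC(=O)/C(C)=C\C)[C@@H]2O[C@]2(C)C(=O)[C@H]1OC(C)=O)[C@@H](C[C@@H]1OC1(C)C)OC(=O)/C(C)=C\C | target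

Total step count: 15. Longest linear sequence: 13 steps (steps 1 to 10, then 13 to 15).

Steps most likely to fail

Step 13. Coupling and ring closure may interfere: bimolecular allylboration or Z to E isomerisation of the enal before the coupling, transfer of the allyl group from boron to copper, or ionisation of the allylic acetate by zerovalent palladium would erode the diastereocontrol or give oligomers. The fallback separates the two events by masking the aldehyde. It sets out from 16 and 12 and comes back at 18. Aldehyde 16 is converted with HC(OEt)3 and a trace of NH4NO3 in EtOH into its diethyl acetal, (Z)-tributyl(4,4-diethoxybut-2-en-2-yl)stannane F1. F1 is coupled with 12 under the same palladium–copper conditions to the acetal-protected oxo-enal (2Z,5S,6E,8R)-1,1-diethoxy-9-[(2S)-3,3-dimethyloxiran-2-yl]-8-hydroxy-3-methyl-4-oxo-7-[(4,4,5,5-tetramethyl-1,3,2-dioxaborolan-2-yl)methyl]nona-2,6-dien-5-yl acetate F2, which cannot react with its own allylboronate. Mild unmasking (LiBF4 in wet MeCN) then releases 17, which should cyclise to 18 under purely intramolecular control.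

Step 10. Tin-to-copper exchange at the hindered, fully substituted alkenylstannane may be slow, so that protodestannylation or homocoupling competes with the alkylation. The fallback uses a palladium cross-coupling of an alkenyl iodide instead. It sets out from 11 and comes back at 12. Iododestannylation of 11 (I2, CH2Cl2, 0 °C, retention) should give S-ethyl (2S,3Z,5R)-2-acetoxy-6-[(2S)-3,3-dimethyloxiran-2-yl]-5-hydroxy-4-iodohex-3-enethioate F3. A Negishi coupling of F3 with IZnCH2Bpin and Pd(PPh3)4 in THF at 23 °C should then give 12, oxidative addition into the C–I bond being much faster than into the thioester.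

Step 14. The peroxide may attack the face opposite to the hydroxyl group (the sterically open face), and the basic peroxide may cleave or epimerise the C6 acetate. The fallback replaces substrate direction under basic conditions by catalyst control under base-free conditions. It sets out from 18 and comes back at 19. Iminium-type epoxidation with aqueous H2O2 and the trifluoroacetate salt of a 9-amino-9-deoxy-epi-cinchona alkaloid (the pseudo-enantiomer that delivers oxygen to the required face) should give 19; no new compound arises (F0).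

Further compounds
F1 | step 13 | (Z)-tributyl(4,4-diethoxybut-2-en-2-yl)stannane | CCCC[Sn](CCCC)(CCCC)/C(C)=C\C(OCC)OCC
F2 | step 13 | (2Z,5S,6E,8R)-1,1-diethoxy-9-[(2S)-3,3-dimethyloxiran-2-yl]-8-hydroxy-3-methyl-4-oxo-7-[(4,4,5,5-tetramethyl-1,3,2-dioxaborolan-2-yl)methyl]nona-2,6-dien-5-yl acetate | CCOC(OCC)/C=C(C)\C(=O)[C@@H](OC(C)=O)/C=C(\CB1OC(C)(C)C(C)(C)O1)[C@H](O)C[C@@H]1OC1(C)C
F3 | step 10 | S-ethyl (2S,3Z,5R)-2-acetoxy-6-[(2S)-3,3-dimethyloxiran-2-yl]-5-hydroxy-4-iodohex-3-enethioate | CCSC(=O)[C@@H](OC(C)=O)/C=C(\I)[C@H](O)C[C@@H]1OC1(C)C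
F0 | step 14 | none | none
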